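**Plan**

1. Retrosynthetic cuts, in order (octahydronaphthalene numbering: C1 quaternary, C2 = CH–CH3, C4=C4a alkene, C5 = CMe2, C8a = ring-fusion CH): the aryl O–SO3H, aryl C–CHO and O-protecting groups; C1–CH3 back to C1–CO2H; the ring-B bond C1–C8a by an Ireland–Claisen retron, which restores an ester O–C4 bond; the benzylic ArCH2–C1 bond; the carbinol/lactone; the acyl bond C4–C4a.
2. Enabling feature: in ring B the quaternary C1 is homoallylic to the alkene (C1–C8a–C4a=C4) and stands 1,4 to C4. With CO2H in place of the C1 methyl, ring B is therefore the [3,3] product of a six-membered lactone (acyl carbon on C1, ring oxygen on C4).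
3. Forward order: ring A comes whole from 2,2-dimethylcyclohexanone and is acylated with a 3-methylglutarate half ester; reduction and lactonisation build a temporary ring; the arene is joined by lactone enolate benzylation; ring B arises in the Claisen ring contraction; CO2H is taken down to CH3; MOM removal, ortho-formylation, sulfation and deallylation finish.
4. Stereochemistry: C2 comes from the chiral pool half ester, the carbinol from a catalyst-controlled CBS reduction, and C1 and C8a from that carbinol by suprafacial transfer through the boat transition state that the lactone enforces.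

Key step: step 10

Remark 1: the target is drawn as a free aryl hydrogen sulfate; 25 and 26 are written in that acid form, although they would be handled as salts and the acid set free only by a cold pass through an H+-form resin.
Remark 2: (R)-methyl hydrogen 3-methylglutarate (8) is taken as a purchasable single enantiomer.
Abbreviation used in names: Ar = 2-(methoxymethoxy)-4,5-bis(prop-2-en-1-yloxy)phenyl.

**Route**

Step 1
Reactants: 1 2,4,5-trihydroxybenzaldehyde
Product: 2 2-hydroxy-4,5-bis(prop-2-en-1-yloxy)benzaldehyde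
Conditions: allyl bromide (2.1 equiv), K2CO3 (2.2 equiv), DMF, rt, N2
Reagents that add atoms: allyl bromide, C=CCBr
Why: Williamson etherification; the 2-hydroxyl is hydrogen-bonded to the formyl group and least nucleophilic, so two equivalents of allyl bromide should take only the 4- and 5-hydroxyls.

Step 2
Reactants: 2 2-hydroxy-4,5-bis(prop-2-en-1-yloxy)benzaldehyde
Product: 3 2-(methoxymethoxy)-4,5-bis(prop-2-en-1-yloxy)benzaldehyde
Conditions: NaH, MOMCl, THF/DMF, 0 °C
Reagents that add atoms: chloromethyl methyl ether, COCCl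
Why: O-alkylation of the remaining phenoxide with MOMCl gives an acetal that withstands the bases and hydrides used later.

Step 3
Reactants: 3 2-(methoxymethoxy)-4,5-bis(prop-2-en-1-yloxy)benzaldehyde
Product: 4 [2-(methoxymethoxy)-4,5-bis(prop-2-en-1-yloxy)phenyl]methanol
Conditions: NaBH4, MeOH/THF, 0 °C
Reagents that add atoms: none
Why: Borohydride reduction of the aryl aldehyde; allyl and MOM ethers are inert.

Step 4
Reactants: 4 [2-(methoxymethoxy)-4,5-bis(prop-2-en-1-yloxy)phenyl]methanol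
Product: 5 1-(bromomethyl)-2-(methoxymethoxy)-4,5-bis(prop-2-en-1-yloxy)benzene
Conditions: PPh3, CBr4, CH2Cl2, 0 °C; used at once
Reagents that add atoms: carbon tetrabromide, BrC(Br)(Br)Br
Why: Appel bromination is neutral and so keeps the acid-sensitive MOM ether.

Step 5
Reactants: 6 2,2-dimethylcyclohexanone
Product: 7 N'-(2,2-dimethylcyclohexylidene)-2,4,6-triisopropylbenzenesulfonohydrazide
Conditions: 2,4,6-(i-Pr)3C6H2SO2NHNH2, HCl (cat.), MeOH, rt
Reagents that add atoms: 2,4,6-triisopropylbenzenesulfonyl hydrazide, CC(C)c1cc(C(C)C)c(S(=O)(=O)NN)c(C(C)C)c1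
Why: Condensation to the arylsulfonylhydrazone needed for a Shapiro reaction.

Step 6
Reactants: 8 (3R)-5-methoxy-3-methyl-5-oxopentanoic acid
Product: 9 methyl (3S)-5-chloro-3-methyl-5-oxopentanoate (same spatial arrangement as 8; the descriptor changes by priority only)
Conditions: (COCl)2, DMF (cat.), CH2Cl2, 0 °C → rt
Reagents that add atoms: oxalyl chloride, O=C(Cl)C(=O)Cl
Why: Acid chloride formation activates the free carboxyl only; the ester and the β-stereocentre are untouched.

Step 7
Reactants: 7 N'-(2,2-dimethylcyclohexylidene)-2,4,6-triisopropylbenzenesulfonohydrazide; 9 methyl (3S)-5-chloro-3-methyl-5-oxopentanoate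
Product: 12 methyl (3R)-5-(6,6-dimethylcyclohex-1-en-1-yl)-3-methyl-5-oxopentanoate, via vinyllithium 10 (not isolated), via vinylzinc chloride 11 (not isolated)
Conditions: n-BuLi (2.1 equiv), THF, −78 → 0 °C; ZnCl2, 0 °C; then 9, Pd(PPh3)4 (5 mol %), 0 °C → rt
Reagents that add atoms: none
Why: The Shapiro reaction gives the alkenyllithium regiospecifically because the other α-carbon is quaternary, and after transmetalation to zinc a Negishi acylation under zerovalent palladium joins it to the acid chloride without touching the methyl ester.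

Step 8
Reactants: 12 methyl (3R)-5-(6,6-dimethylcyclohex-1-en-1-yl)-3-methyl-5-oxopentanoate
Product: 14 (4R,6R)-6-(6,6-dimethylcyclohex-1-en-1-yl)-4-methyloxan-2-one, via hydroxy ester 13 (not isolated)
Conditions: (S)-2-methyl-CBS-oxazaborolidine [(S)-1-methyl-3,3-diphenyltetrahydro-1H,3H-pyrrolo[1,2-c][1,3,2]oxazaborole] (20 mol %), catecholborane, PhMe, −78 °C; then pyridinium p-toluenesulfonate (cat.), PhMe, 60 °C
Reagents that add atoms: none
Why: Corey–Bakshi–Shibata reduction with the cyclohexenyl group as the large substituent should set the (5R) carbinol under catalyst control, and mild acid then closes the δ-lactone with methyl and alkenyl groups cis.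

Step 9
Reactants: 14 (4R,6R)-6-(6,6-dimethylcyclohex-1-en-1-yl)-4-methyloxan-2-one; 5 1-(bromomethyl)-2-(methoxymethoxy)-4,5-bis(prop-2-en-1-yloxy)benzene
Product: 15 (3S,4R,6R)-3-(Ar-methyl)-6-(6,6-dimethylcyclohex-1-en-1-yl)-4-methyloxan-2-one (3,4-trans expected as the major epimer)
Conditions: LiN(i-Pr)2, THF, −78 °C; then 5, −78 → −30 °C
Reagents that add atoms: none
Why: Alkylation of the lactone lithium enolate with a reactive benzylic bromide, expected anti to the 4-methyl group; the C3 configuration is erased in step 10, so either epimer serves.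

Step 10
Reactants: 15 (3S,4R,6R)-3-(Ar-methyl)-6-(6,6-dimethylcyclohex-1-en-1-yl)-4-methyloxan-2-one
Product: 18 (1S,2R,8aR)-1-(Ar-methyl)-2,5,5-trimethyl-1,2,3,5,6,7,8,8a-octahydronaphthalene-1-carboxylic acid (carboxyl cis to the ring-A C8 methylene; benzyl, C2 methyl and H-8a on the other face), via silyl ketene acetal 16 (not isolated), via trimethylsilyl ester 17 (not isolated)
Conditions: LiN(i-Pr)2, THF, −78 °C; Me3SiCl/Et3N, −78 °C → rt; PhMe, 110 °C; then H2O/THF, citric acid work-up
Reagents that add atoms: none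
Why: Deprotonation at C3 and O-silylation give the cyclic silyl ketene acetal 16, which on heating undergoes a [3,3]-sigmatropic Ireland–Claisen rearrangement: the allylic C6–O bond of the lactone breaks, lactone C3 bonds to the CH carbon of the ring-A alkene, and the double bond moves to C4=C4a of the product. The closest known reaction type is the Claisen rearrangement of silyl enolates of δ-alkenyl δ-lactones to cyclohex-3-enecarboxylic acids. Ring B is closed by contraction of the six-membered lactone; the two-carbon bridge between the termini of the allyl vinyl ether forces a boat-like transition state shaped like bicyclo[2.2.2]octane. The quaternary C1 and the ring-fusion C8a are both set by suprafacial transfer from the (6R) carbinol carbon: the ring-A methylene (outside substituent of the alkene) ends cis to the carboxyl and H-8a cis to the benzyl group, while the 4-methyl group, cis to the alkenyl group in the lactone, ends cis to the benzyl group. The step needs only this facial control, which the tether secures because no chair alternative can be reached, and O- over C-silylation, which the in situ Me3SiCl/Et3N quench secures. The alkene position is fixed by the pericyclic array, so no olefin regioisomer can form.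

Step 11
Reactants: 18 (1S,2R,8aR)-1-(Ar-methyl)-2,5,5-trimethyl-1,2,3,5,6,7,8,8a-octahydronaphthalene-1-carboxylic acid
Product: 19 [(1S,2R,8aR)-1-(Ar-methyl)-2,5,5-trimethyl-1,2,3,5,6,7,8,8a-octahydronaphthalen-1-yl]methanol
Conditions: LiAlH4, THF, 0 °C → reflux
Reagents that add atoms: none
Why: Hydride reduction of the hindered carboxylic acid to the primary alcohol; ethers and the trisubstituted alkene are inert.

Step 12
Reactants: 19 [(1S,2R,8aR)-1-(Ar-methyl)-2,5,5-trimethyl-1,2,3,5,6,7,8,8a-octahydronaphthalen-1-yl]methanol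
Product: 20 (1S,2R,8aR)-1-(Ar-methyl)-2,5,5-trimethyl-1,2,3,5,6,7,8,8a-octahydronaphthalene-1-carbaldehyde
Conditions: Dess–Martin periodinane, pyridine, CH2Cl2, rt
Reagents that add atoms: none
Why: Dess–Martin oxidation gives the non-enolisable neopentyl aldehyde without touching the electron-rich arene or the alkenes.

Step 13
Reactants: 20 (1S,2R,8aR)-1-(Ar-methyl)-2,5,5-trimethyl-1,2,3,5,6,7,8,8a-octahydronaphthalene-1-carbaldehyde
Product: 22 1-{[(1R,2R,8aS)-1,2,5,5-tetramethyl-1,2,3,5,6,7,8,8a-octahydronaphthalen-1-yl]methyl}-2-(methoxymethoxy)-4,5-bis(prop-2-en-1-yloxy)benzene, via tosylhydrazone 21 (not isolated)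
Conditions: TsNHNH2, THF, 50 °C; then catecholborane, CHCl3, 0 °C → rt; NaOAc·3H2O, 60 °C
Reagents that add atoms: none
Why: Caglioti-type deoxygenation: hydride adds to the hydrazone C=N, sulfinate leaves and the diazene loses N2, turning CHO into CH3 without the strong base and heat that the allyl ethers would not survive.

Step 14
Reactants: 22 1-{[(1R,2R,8aS)-1,2,5,5-tetramethyl-1,2,3,5,6,7,8,8a-octahydronaphthalen-1-yl]methyl}-2-(methoxymethoxy)-4,5-bis(prop-2-en-1-yloxy)benzene
Product: 23 2-{[(1R,2R,8aS)-1,2,5,5-tetramethyl-1,2,3,5,6,7,8,8a-octahydronaphthalen-1-yl]methyl}-4,5-bis(prop-2-en-1-yloxy)phenol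
Conditions: HCl (cat.), MeOH/THF, rt
Reagents that add atoms: none
Why: Acid-catalysed acetal exchange with methanol removes the MOM group under conditions too mild to protonate the ring alkene or cleave the allyl ethers.

Step 15
Reactants: 23 2-{[(1R,2R,8aS)-1,2,5,5-tetramethyl-1,2,3,5,6,7,8,8a-octahydronaphthalen-1-yl]methyl}-4,5-bis(prop-2-en-1-yloxy)phenol
Product: 24 2-hydroxy-3-{[(1R,2R,8aS)-1,2,5,5-tetramethyl-1,2,3,5,6,7,8,8a-octahydronaphthalen-1-yl]methyl}-5,6-bis(prop-2-en-1-yloxy)benzaldehyde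
Conditions: MgCl2, Et3N, (CH2O)n, MeCN, 80 °C
Reagents that add atoms: formaldehyde (as paraformaldehyde), C=O
Why: Magnesium phenoxide-directed ortho-formylation: formaldehyde is delivered within the chelate to the only free ortho position, and the benzylic alkoxide is oxidised by a second formaldehyde in an Oppenauer-type hydride transfer.

Step 16
Reactants: 24 2-hydroxy-3-{[(1R,2R,8aS)-1,2,5,5-tetramethyl-1,2,3,5,6,7,8,8a-octahydronaphthalen-1-yl]methyl}-5,6-bis(prop-2-en-1-yloxy)benzaldehyde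
Product: 25 2-formyl-6-{[(1R,2R,8aS)-1,2,5,5-tetramethyl-1,2,3,5,6,7,8,8a-octahydronaphthalen-1-yl]methyl}-3,4-bis(prop-2-en-1-yloxy)phenyl hydrogen sulfate (handled as its pyridinium salt)
Conditions: SO3·pyridine, pyridine, 50 °C
Reagents that add atoms: sulfur trioxide–pyridine complex, O=S(=O)=O.c1ccncc1
Why: O-sulfonation of a phenol by the SO3·pyridine complex; only one hydroxyl is free, so no site selectivity is needed.

Step 17
Reactants: 25 2-formyl-6-{[(1R,2R,8aS)-1,2,5,5-tetramethyl-1,2,3,5,6,7,8,8a-octahydronaphthalen-1-yl]methyl}-3,4-bis(prop-2-en-1-yloxy)phenyl hydrogen sulfate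
Product: 26 2-formyl-3,4-dihydroxy-6-{[(1R,2R,8aS)-1,2,5,5-tetramethyl-1,2,3,5,6,7,8,8a-octahydronaphthalen-1-yl]methyl}phenyl hydrogen sulfate
Conditions: Pd(PPh3)4 (5 mol %), N-methylaniline, THF, rt, degassed; then H+-form sulfonic acid resin, MeOH/H2O, 0 °C
Reagents that add atoms: none
Why: Tsuji–Trost deallylation under zerovalent palladium with N-methylaniline as allyl acceptor is neutral and should leave the aryl sulfate, the aldehyde and the ring alkene untouched.

**Compound list**

1 | 2,4,5-trihydroxybenzaldehyde | O=Cc1cc(O)c(O)cc1O | starting material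
2 | 2-hydroxy-4,5-bis(prop-2-en-1-yloxy)benzaldehyde | O=Cc1cc(OCC=C)c(OCC=C)cc1O | intermediate
3 | 2-(methoxymethoxy)-4,5-bis(prop-2-en-1-yloxy)benzaldehyde | O=Cc1cc(OCC=C)c(OCC=C)cc1OCOC | intermediate
4 | [2-(methoxymethoxy)-4,5-bis(prop-2-en-1-yloxy)phenyl]methanol | OCc1cc(OCC=C)c(OCC=C)cc1OCOC | intermediate
5 | 1-(bromomethyl)-2-(methoxymethoxy)-4,5-bis(prop-2-en-1-yloxy)benzene | BrCc1cc(OCC=C)c(OCC=C)cc1OCOC | intermediate
6 | 2,2-dimethylcyclohexanone | CC1(C)CCCCC1=O | starting material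
7 | N'-(2,2-dimethylcyclohexylidene)-2,4,6-triisopropylbenzenesulfonohydrazide | CC(C)c1cc(C(C)C)c(S(=O)(=O)NN=C2CCCCC2(C)C)c(C(C)C)c1 | intermediate
8 | (3R)-5-methoxy-3-methyl-5-oxopentanoic acid | COC(=O)C[C@H](C)CC(=O)O | starting material
9 | methyl (3S)-5-chloro-3-methyl-5-oxopentanoate | COC(=O)C[C@H](C)CC(=O)Cl | intermediate
10 | (6,6-dimethylcyclohex-1-en-1-yl)lithium | [Li]C1=CCCCC1(C)C | intermediate
11 | chloro(6,6-dimethylcyclohex-1-en-1-yl)zinc | Cl[Zn]C1=CCCCC1(C)C | intermediate
12 | methyl (3R)-5-(6,6-dimethylcyclohex-1-en-1-yl)-3-methyl-5-oxopentanoate | COC(=O)C[C@H](C)CC(=O)C1=CCCCC1(C)C | intermediate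
13 | methyl (3R,5R)-5-(6,6-dimethylcyclohex-1-en-1-yl)-5-hydroxy-3-methylpentanoate | COC(=O)C[C@H](C)C[C@@H](O)C1=CCCCC1(C)C | intermediate
14 | (4R,6R)-6-(6,6-dimethylcyclohex-1-en-1-yl)-4-methyloxan-2-one | O=C1C[C@H](C)C[C@H](C2=CCCCC2(C)C)O1 | intermediate
15 | (3S,4R,6R)-3-(Ar-methyl)-6-(6,6-dimethylcyclohex-1-en-1-yl)-4-methyloxan-2-one | O=C1[C@@H](Cc2cc(OCC=C)c(OCC=C)cc2OCOC)[C@H](C)C[C@H](C2=CCCCC2(C)C)O1 | intermediate
16 | (2R,4R)-5-(Ar-methyl)-2-(6,6-dimethylcyclohex-1-en-1-yl)-4-methyl-6-(trimethylsilyloxy)-3,4-dihydro-2H-pyran | C[Si](C)(C)OC1=C(Cc2cc(OCC=C)c(OCC=C)cc2OCOC)[C@H](C)C[C@H](C2=CCCCC2(C)C)O1 | intermediate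
17 | trimethylsilyl (1S,2R,8aR)-1-(Ar-methyl)-2,5,5-trimethyl-1,2,3,5,6,7,8,8a-octahydronaphthalene-1-carboxylate | C[C@@H]1CC=C2[C@@H](CCCC2(C)C)[C@]1(C(=O)O[Si](C)(C)C)Cc1cc(OCC=C)c(OCC=C)cc1OCOC | intermediate
18 | (1S,2R,8aR)-1-(Ar-methyl)-2,5,5-trimethyl-1,2,3,5,6,7,8,8a-octahydronaphthalene-1-carboxylic acid | C[C@@H]1CC=C2[C@@H](CCCC2(C)C)[C@]1(C(=O)O)Cc1cc(OCC=C)c(OCC=C)cc1OCOC | intermediate
19 | [(1S,2R,8aR)-1-(Ar-methyl)-2,5,5-trimethyl-1,2,3,5,6,7,8,8a-octahydronaphthalen-1-yl]methanol | C[C@@H]1CC=C2[C@@H](CCCC2(C)C)[C@]1(CO)Cc1cc(OCC=C)c(OCC=C)cc1OCOC | intermediate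
20 | (1S,2R,8aR)-1-(Ar-methyl)-2,5,5-trimethyl-1,2,3,5,6,7,8,8a-octahydronaphthalene-1-carbaldehyde | C[C@@H]1CC=C2[C@@H](CCCC2(C)C)[C@]1(C=O)Cc1cc(OCC=C)c(OCC=C)cc1OCOC | intermediate
21 | N'-{[(1S,2R,8aR)-1-(Ar-methyl)-2,5,5-trimethyl-1,2,3,5,6,7,8,8a-octahydronaphthalen-1-yl]methylidene}-4-methylbenzenesulfonohydrazide | C[C@@H]1CC=C2[C@@H](CCCC2(C)C)[C@]1(C=NNS(=O)(=O)c1ccc(C)cc1)Cc1cc(OCC=C)c(OCC=C)cc1OCOC | intermediate
22 | 1-{[(1R,2R,8aS)-1,2,5,5-tetramethyl-1,2,3,5,6,7,8,8a-octahydronaphthalen-1-yl]methyl}-2-(methoxymethoxy)-4,5-bis(prop-2-en-1-yloxy)benzene | C[C@@H]1CC=C2[C@@H](CCCC2(C)C)[C@]1(C)Cc1cc(OCC=C)c(OCC=C)cc1OCOC | intermediate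
23 | 2-{[(1R,2R,8aS)-1,2,5,5-tetramethyl-1,2,3,5,6,7,8,8a-octahydronaphthalen-1-yl]methyl}-4,5-bis(prop-2-en-1-yloxy)phenol | C[C@@H]1CC=C2[C@@H](CCCC2(C)C)[C@]1(C)Cc1cc(OCC=C)c(OCC=C)cc1O | intermediate
24 | 2-hydroxy-3-{[(1R,2R,8aS)-1,2,5,5-tetramethyl-1,2,3,5,6,7,8,8a-octahydronaphthalen-1-yl]methyl}-5,6-bis(prop-2-en-1-yloxy)benzaldehyde | C[C@@H]1CC=C2[C@@H](CCCC2(C)C)[C@]1(C)Cc1cc(OCC=C)c(OCC=C)c(C=O)c1O | intermediate
25 | 2-formyl-6-{[(1R,2R,8aS)-1,2,5,5-tetramethyl-1,2,3,5,6,7,8,8a-octahydronaphthalen-1-yl]methyl}-3,4-bis(prop-2-en-1-yloxy)phenyl hydrogen sulfate | C[C@@H]1CC=C2[C@@H](CCCC2(C)C)[C@]1(C)Cc1cc(OCC=C)c(OCC=C)c(C=O)c1OS(=O)(=O)O | intermediate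
26 | 2-formyl-3,4-dihydroxy-6-{[(1R,2R,8aS)-1,2,5,5-tetramethyl-1,2,3,5,6,7,8,8a-octahydronaphthalen-1-yl]methyl}phenyl hydrogen sulfate | C[C@@H]1CC=C2[C@@H](CCCC2(C)C)[C@]1(C)Cc1cc(O)c(O)c(C=O)c1OS(=O)(=O)O | target

**Totals**

Total step count: 17.
Longest linear sequence: 13 steps (steps 1–4, then 9–17).

**Steps most likely to fail**

Step 10. The rearrangement must pass through a crowded boat transition state while a tetrasubstituted silyl ketene acetal survives at 110 °C. It may stall, with C-silylation or loss of the ketene acetal taking over. Fallback, setting out from 15 and coming back at 19: lactone 15 would be reduced with (i-Bu)2AlH (CH2Cl2, −78 °C) to the lactol (3S,4R,6R)-3-(Ar-methyl)-6-(6,6-dimethylcyclohex-1-en-1-yl)-4-methyloxan-2-ol F1. MsCl/Et3N would dehydrate it to the cyclic enol ether (2R,4R)-5-(Ar-methyl)-2-(6,6-dimethylcyclohex-1-en-1-yl)-4-methyl-3,4-dihydro-2H-pyran F2. (i-Bu)3Al in CH2Cl2 at rt would then promote the Claisen rearrangement of this neutral 2-alkenyl dihydropyran by Lewis acid activation at the ring oxygen, through the same boat array, and reduce the aldehyde formed. This returns to the route at alcohol 19 and bypasses acid 18 and step 11.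

Step 15. Delivery of formaldehyde to the position flanked by the hydroxyl and an allyloxy group, next to a bulky benzylic substituent, may be slow and may stop at the hydroxymethyl stage. Fallback, setting out from 23 and coming back at 24: phenol 23 would be iodinated ortho to the hydroxyl with I2/morpholine to give 2-iodo-6-{[(1R,2R,8aS)-1,2,5,5-tetramethyl-1,2,3,5,6,7,8,8a-octahydronaphthalen-1-yl]methyl}-3,4-bis(prop-2-en-1-yloxy)phenol F3. After deprotonation with NaH, iodine–lithium exchange with t-BuLi at −78 °C and a DMF quench would give aldehyde 24.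

Step 16. Sulfation of a hindered, hydrogen-bonded phenol may be incomplete, and the sulfate monoester may hydrolyse on acidic contact during isolation. Fallback, setting out from 24 and coming back at 25: phenol 24 would be converted with 2,2,2-trichloroethyl chlorosulfate, Et3N and DMAP into the neutral diester 2-formyl-6-{[(1R,2R,8aS)-1,2,5,5-tetramethyl-1,2,3,5,6,7,8,8a-octahydronaphthalen-1-yl]methyl}-3,4-bis(prop-2-en-1-yloxy)phenyl 2,2,2-trichloroethyl sulfate F4, which can be chromatographed. Zn and HCO2NH4 in MeOH would then unmask the monoester 25.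

**Further compounds**

F1 | step 10 | (3S,4R,6R)-3-(Ar-methyl)-6-(6,6-dimethylcyclohex-1-en-1-yl)-4-methyloxan-2-ol (anomer mixture) | OC1[C@@H](Cc2cc(OCC=C)c(OCC=C)cc2OCOC)[C@H](C)C[C@H](C2=CCCCC2(C)C)O1
F2 | step 10 | (2R,4R)-5-(Ar-methyl)-2-(6,6-dimethylcyclohex-1-en-1-yl)-4-methyl-3,4-dihydro-2H-pyran | C[C@@H]1C[C@H](C2=CCCCC2(C)C)OC=C1Cc1cc(OCC=C)c(OCC=C)cc1OCOC
F3 | step 15 | 2-iodo-6-{[(1R,2R,8aS)-1,2,5,5-tetramethyl-1,2,3,5,6,7,8,8a-octahydronaphthalen-1-yl]methyl}-3,4-bis(prop-2-en-1-yloxy)phenol | C[C@@H]1CC=C2[C@@H](CCCC2(C)C)[C@]1(C)Cc1cc(OCC=C)c(OCC=C)c(I)c1O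
F4 | step 16 | 2-formyl-6-{[(1R,2R,8aS)-1,2,5,5-tetramethyl-1,2,3,5,6,7,8,8a-octahydronaphthalen-1-yl]methyl}-3,4-bis(prop-2-en-1-yloxy)phenyl 2,2,2-trichloroethyl sulfate | C[C@@H]1CC=C2[C@@H](CCCC2(C)C)[C@]1(C)Cc1cc(OCC=C)c(OCC=C)c(C=O)c1OS(=O)(=O)OCC(Cl)(Cl)Cl
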